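The pyran ring is cut across C2–C3 and C4–C4a, which leaves an aryl enol ether (O1–C2 already joined) and a two-carbon enol silane. In the key step a confined chiral Brønsted acid protonates the enol ether to the aryl oxocarbenium ion C4a=C8a–O1+=C2; the enol silane bonds to C2 and the cation that appears at C4 is trapped by C4a, the only unsubstituted carbon of the penta-oxygenated benzene ring, so the chromene and the C2 stereocentre arise in one operation. The precursor is a 2-aryloxy-1-alkene carrying a trans-2,6-dimethylcyclohexanone (auxiliary-controlled Michael addition, then octalone equilibration); its carbonyl becomes the exocyclic methylene last.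

Key step: step 10

Assumption: the sense of induction of the chiral acid in step 10 cannot be predicted with certainty, so the catalyst antipode that gives (S) at C2 is chosen after a first experiment; both antipodes are accessible from (R)- or (S)-BINOL.

Step 1
Reactants: 1 2,6-dimethylcyclohexan-1-one (cis/trans mixture); 2 (S)-1-phenylethan-1-amine
Product: 3 (S)-N-(2,6-dimethylcyclohexylidene)-1-phenylethan-1-amine (ring epimers)
Conditions: TsOH·H2O (cat.), toluene, reflux, Dean–Stark
Reagents that add atoms: none
Why: Acid-catalysed imine condensation driven by azeotropic removal of water; the ring stereocentres are labile through imine–enamine tautomerism and are fixed in steps 2 and 3.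

Step 2
Reactants: 3; 4 but-3-en-2-one
Product: 6 (2R)-2,6-dimethyl-2-(3-oxobutyl)cyclohexan-1-one (C6 epimers), via imine adduct 5 (not isolated)
Conditions: 4 (1.5 equiv), THF, 45 °C; then 10% aq AcOH, 23 °C
Reagents that add atoms: water, O
Why: Deracemising Michael addition of a chiral imine (d'Angelo reaction), in which the secondary enamine tautomer adds to the enone through an aza-ene-like chair transition state on the face anti to the phenyl group of the auxiliary, which should set the quaternary centre as R before hydrolysis releases the ketone.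

Step 3
Reactants: 6
Product: 7 (4aR,8R)-4a,8-dimethyl-4,4a,5,6,7,8-hexahydronaphthalen-2(3H)-one
Conditions: NaOMe, MeOH, 65 °C
Reagents that add atoms: none
Why: Intramolecular aldol condensation (second stage of a Robinson annulation) under equilibrating base, in which C8 epimerises through the extended dienolate to the equatorial methyl trans to the axial angular methyl, so the secondary methyl centre is set by thermodynamic control in the bicycle (the minor cis epimer is removed by chromatography).

Step 4
Reactants: 7
Product: 8 (4aR,8R)-2,4a,8-trimethyl-2,3,4,4a,5,6,7,8-octahydronaphthalen-2-ol (C2 epimers)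
Conditions: MeLi, Et2O, −78 °C; H2O
Reagents that add atoms: methyllithium (MeLi), [Li+].[CH3-]
Why: 1,2-Addition of MeLi to the enone carbonyl; the configuration of the new carbinol carbon does not matter because that carbon becomes a ketone again in step 5.

Step 5
Reactants: 8
Product: 10 (2R,6R)-2,6-dimethyl-2-(3-oxobutyl)cyclohexan-1-one, via hydroxy aldehyde 9 (not isolated)
Conditions: O3, CH2Cl2–MeOH, −78 °C; Me2S; then NaIO4, THF–H2O, 23 °C
Reagents that add atoms: ozone, O=[O+][O-]
Why: Ozonolysis of the trisubstituted alkene with reductive work-up, then periodate (Malaprade) cleavage of the α-hydroxy aldehyde, excises the former vinyl carbon and returns the 1,5-diketone under neutral, non-enolising conditions, so the trans relationship fixed in step 3 should be kept.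

Step 6
Reactants: 10
Product: 11 4-[(1R,3R)-1,3-dimethyl-2-oxocyclohexyl]but-1-en-2-yl trifluoromethanesulfonate
Conditions: LiN(iPr)2 (1.05 equiv), THF, −78 °C; PhNTf2, −78 → 0 °C
Reagents that add atoms: N-phenylbis(trifluoromethanesulfonimide), O=S(=O)(N(c1ccccc1)S(=O)(=O)C(F)(F)F)C(F)(F)F
Why: Kinetic deprotonation should occur at the unhindered methyl group of the side-chain ketone and not at the tertiary α-CH of the hindered ring ketone, and O-triflation of that terminal enolate gives the vinyl triflate without touching the ring stereocentres.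

Step 7
Reactants: 12 1,2,3-trimethoxybenzene
Product: 13 1,5-dibromo-2,3,4-trimethoxybenzene
Conditions: NBS (2.2 equiv), MeCN, 23 → 60 °C
Reagents that add atoms: N-bromosuccinimide, O=C1CCC(=O)N1Br
Why: Twofold electrophilic aromatic bromination, the first at C4 and the second at C6, each ortho to one outer methoxy group and para to the other, in preference to C5 next to the first bromine.

Step 8
Reactants: 13
Product: 14 4,5,6-trimethoxybenzene-1,3-diol
Conditions: Pd2(dba)3 (2 mol %), 2-di-tert-butylphosphino-2′,4′,6′-triisopropylbiphenyl (8 mol %), KOH, 1,4-dioxane–H2O, 100 °C, argon; then aq HCl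
Reagents that add atoms: potassium hydroxide, [K+].[OH-]
Why: Palladium-catalysed hydroxylation of aryl bromides (C–O coupling with hydroxide on a bulky biaryl phosphine catalyst) should convert both C–Br bonds, and the oxidation-prone symmetric resorcinol is kept under argon.

Step 9
Reactants: 11; 14
Product: 15 (2R,6R)-2-{3-[(5-hydroxy-2,3,4-trimethoxyphenyl)oxy]but-3-en-1-yl}-2,6-dimethylcyclohexan-1-one
Conditions: Pd2(dba)3 (2.5 mol %), 2-(di-tert-butylphosphino)biphenyl (6 mol %), K3PO4, 14 (3 equiv), toluene, 80 °C, argon
Reagents that add atoms: none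
Why: Palladium-catalysed C–O cross-coupling of a vinyl triflate with a phenol gives the aryl enol ether; the two hydroxyl groups of 14 are equivalent by symmetry, so an excess of the diol secures mono-vinylation without a regiochemical question, and the phosphate base should be too weak to enolise the hindered ketone.

Step 10
Reactants: 15; 16 trimethyl(vinyloxy)silane
Product: 18 (2R,6R)-2-{2-[(2S)-5-hydroxy-6,7,8-trimethoxy-2-methyl-2H-chromen-2-yl]ethyl}-2,6-dimethylcyclohexan-1-one, via 4-silyloxychroman 17 (not isolated)
Conditions: confined chiral imidodiphosphorimidate Brønsted acid (IDPi, 3,3′-diaryl-BINOL-derived, 5 mol %), 16 (4 equiv, slow addition), toluene, −40 → 0 °C; aq NaHCO3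
Reagents that add atoms: none
Why: Proposed new method: the acid C-protonates the enol ether to the aryl oxocarbenium ion (C4a=C8a–O1+=C2) held as a contact ion pair, the CH2 terminus of 16 adds to C2 (C3–C2 bond), the silyloxycarbenium carbon C4 so formed is attacked by C4a (C4–C4a bond) with return of the proton, and on warming the acid eliminates Me3SiOH across C3–C4 of 17. The closest known reactions are the oxa-Povarov [4+2] annulation of aryl oxocarbenium ions with alkenes and the confined-acid-catalysed Mukaiyama additions of acetaldehyde enol silanes and of silyl nucleophiles to methyl alkyl ketones, in which such catalysts tell a methyl from a larger alkyl group. The pyran ring closes by a 6-exo-trig Friedel–Crafts attack, the whole being a stepwise polar [4+2] annulation. C2 is set by catalyst control, the chiral anion pocket differentiating the diastereotopic faces of the oxocarbenium carbon (methyl against the 2-cyclohexylethyl arm) while the ring stereocentres are too remote to interfere, and the C4 centre of 17 is destroyed by the elimination. The step needs protonation of the 1,1-disubstituted enol ether in preference to 16 and to the product alkene (slow addition, low temperature) and ring closure at one site only, which the single free arene position C4a secures; keeping the ring carbon as a hindered ketone and not yet as the exocyclic alkene rules out a cation–olefin (Prins) cyclisation onto C2.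

Step 11
Reactants: 18
Product: 19 (2S)-2-{2-[(1R,3R)-1,3-dimethyl-2-methylidenecyclohexyl]ethyl}-6,7,8-trimethoxy-2-methyl-2H-chromen-5-ol
Conditions: Cp2Ti(μ-CH2)(μ-Cl)AlMe2 (Tebbe reagent, 3 equiv), pyridine, THF–toluene, −40 → 23 °C; aq NaOH
Reagents that add atoms: Tebbe reagent Cp2Ti(μ-CH2)(μ-Cl)AlMe2 (the dative Cl→Al contact of the chloride bridge is not drawn), C[Al](C)C[Ti](Cl)(C1C=CC=C1)C1C=CC=C1
Why: Tebbe methylenation (titanium methylidene [2+2] addition and cycloreversion) olefinates hindered, enolisable ketones without base, so the adjacent stereocentres should survive, one extra equivalent covers the phenol, and the non-acidic conditions spare the chromene and the new 1,1-disubstituted alkene.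

Compound list
1 | 2,6-dimethylcyclohexan-1-one (cis/trans mixture) | CC1CCCC(C)C1=O | starting material
2 | (S)-1-phenylethan-1-amine | C[C@H](N)c1ccccc1 | starting material
3 | (S)-N-(2,6-dimethylcyclohexylidene)-1-phenylethan-1-amine (ring epimers) | C[C@H](N=C1C(C)CCCC1C)c1ccccc1 | intermediate
4 | but-3-en-2-one | C=CC(C)=O | starting material
5 | imine adduct, (S)-N-[(2R)-2,6-dimethyl-2-(3-oxobutyl)cyclohexylidene]-1-phenylethan-1-amine (C6 epimers) | C[C@H](N=C1C(C)CCC[C@]1(C)CCC(C)=O)c1ccccc1 | intermediate
6 | (2R)-2,6-dimethyl-2-(3-oxobutyl)cyclohexan-1-one (C6 epimers) | O=C1C(C)CCC[C@]1(C)CCC(C)=O | intermediate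
7 | (4aR,8R)-4a,8-dimethyl-4,4a,5,6,7,8-hexahydronaphthalen-2(3H)-one | O=C1C=C2[C@H](C)CCC[C@]2(C)CC1 | intermediate
8 | (4aR,8R)-2,4a,8-trimethyl-2,3,4,4a,5,6,7,8-octahydronaphthalen-2-ol (C2 epimers) | CC1(O)C=C2[C@H](C)CCC[C@]2(C)CC1 | intermediate
9 | hydroxy aldehyde, 4-[(1R,3R)-1,3-dimethyl-2-oxocyclohexyl]-2-hydroxy-2-methylbutanal (C2 epimers) | O=C1[C@H](C)CCC[C@]1(C)CCC(C)(O)C=O | intermediate
10 | (2R,6R)-2,6-dimethyl-2-(3-oxobutyl)cyclohexan-1-one | O=C1[C@H](C)CCC[C@]1(C)CCC(C)=O | intermediate
11 | 4-[(1R,3R)-1,3-dimethyl-2-oxocyclohexyl]but-1-en-2-yl trifluoromethanesulfonate | O=C1[C@H](C)CCC[C@]1(C)CCC(=C)OS(=O)(=O)C(F)(F)F | intermediate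
12 | 1,2,3-trimethoxybenzene | COc1cccc(OC)c1OC | starting material
13 | 1,5-dibromo-2,3,4-trimethoxybenzene | COc1c(Br)cc(Br)c(OC)c1OC | intermediate
14 | 4,5,6-trimethoxybenzene-1,3-diol | COc1c(O)cc(O)c(OC)c1OC | intermediate
15 | (2R,6R)-2-{3-[(5-hydroxy-2,3,4-trimethoxyphenyl)oxy]but-3-en-1-yl}-2,6-dimethylcyclohexan-1-one | O=C1[C@H](C)CCC[C@]1(C)CCC(=C)Oc1cc(O)c(OC)c(OC)c1OC | intermediate
16 | trimethyl(vinyloxy)silane | C=CO[Si](C)(C)C | starting material
17 | 4-silyloxychroman, (2R,6R)-2-(2-{(2S)-5-hydroxy-6,7,8-trimethoxy-2-methyl-4-[(trimethylsilyl)oxy]-3,4-dihydro-2H-chromen-2-yl}ethyl)-2,6-dimethylcyclohexan-1-one (C4 epimers) | O=C1[C@H](C)CCC[C@]1(C)CC[C@@]1(C)CC(O[Si](C)(C)C)c2c(O)c(OC)c(OC)c(OC)c2O1 | intermediate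
18 | (2R,6R)-2-{2-[(2S)-5-hydroxy-6,7,8-trimethoxy-2-methyl-2H-chromen-2-yl]ethyl}-2,6-dimethylcyclohexan-1-one | O=C1[C@H](C)CCC[C@]1(C)CC[C@@]1(C)C=Cc2c(O)c(OC)c(OC)c(OC)c2O1 | intermediate
19 | (2S)-2-{2-[(1R,3R)-1,3-dimethyl-2-methylidenecyclohexyl]ethyl}-6,7,8-trimethoxy-2-methyl-2H-chromen-5-ol | C=C1[C@H](C)CCC[C@]1(C)CC[C@@]1(C)C=Cc2c(O)c(OC)c(OC)c(OC)c2O1 | target

Total step count: 11. Longest linear sequence: 9 steps (steps 1–6 and 9–11); the arene branch (steps 7 and 8) joins at step 9.

Steps most likely to fail

Step 10 (Proposed new method).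
- What may go wrong: weak facial discrimination between the methyl group and the alkyl arm at the oxocarbenium carbon; unproductive protodesilylation of the enol silane that drains the proton; C-alkylation of a second arene by the oxocarbenium ion; loss of the phenol from the open aldehyde stage followed by uncatalysed re-closure, which would erode the configuration at C2.
- Fallback (known chemistry; sets out from 10 and comes back at 18): (Z)-2-ethoxyvinyllithium in THF at −78 °C should add to the side-chain ketone of 10 to give the ethoxyvinyl carbinol F1. Dilute aqueous HCl should convert this to the β-methyl enal F2. Heating F2 with 14 and ethylenediammonium diacetate in toluene (attack at C4a, dehydration, oxa-6π electrocyclisation) should close the chromene and give 18 together with its C2 epimer F3. C2 is then not set by a reagent, and the two epimers are parted by preparative HPLC on a chiral stationary phase before step 11.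

Step 9.
- What may go wrong: double vinylation of the diol; base-induced elimination of the triflate; oxidative degradation of the electron-rich diol under the coupling conditions.
- Fallback (sets out from 11 and comes back at 15): Miyaura borylation of 11 (B2pin2, PdCl2(PPh3)2, PPh3, KOPh, toluene, 50 °C) should give the alkenyl boronate F4. Chan–Lam coupling of F4 with 14 (Cu(OAc)2, Et3N, 4 Å molecular sieves, CH2Cl2, 23 °C, argon) should then form the same aryl enol ether 15 with the polarity of the alkenyl partner reversed.

Step 11.
- What may go wrong: incomplete olefination of the hindered ketone; consumption of the reagent by the phenol; Lewis-acid ionisation of the chromene C2–O1 bond.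
- Fallback (sets out from 18 and comes back at 19): Peterson olefination. Me3SiCH2Li with CeCl3 in THF at −78 °C should add to the ketone to give the β-hydroxysilane F5, and KH in THF should bring about syn-elimination to the exocyclic alkene 19.

Further compounds
F1 | step 10 | (2R,6R)-2-[(4Z)-5-ethoxy-3-hydroxy-3-methylpent-4-en-1-yl]-2,6-dimethylcyclohexan-1-one (carbinol epimers) | O=C1[C@H](C)CCC[C@]1(C)CCC(C)(O)/C=C\OCC
F2 | step 10 | 5-[(1R,3R)-1,3-dimethyl-2-oxocyclohexyl]-3-methylpent-2-enal (E/Z mixture) | O=C1[C@H](C)CCC[C@]1(C)CCC(C)=CC=O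
F3 | step 10 | (2R,6R)-2-{2-[(2R)-5-hydroxy-6,7,8-trimethoxy-2-methyl-2H-chromen-2-yl]ethyl}-2,6-dimethylcyclohexan-1-one | O=C1[C@H](C)CCC[C@]1(C)CC[C@]1(C)C=Cc2c(O)c(OC)c(OC)c(OC)c2O1
F4 | step 9 | (2R,6R)-2,6-dimethyl-2-[3-(4,4,5,5-tetramethyl-1,3,2-dioxaborolan-2-yl)but-3-en-1-yl]cyclohexan-1-one | O=C1[C@H](C)CCC[C@]1(C)CCC(=C)B1OC(C)(C)C(C)(C)O1
F5 | step 11 | (2S)-2-{2-[(1R,3R)-2-hydroxy-1,3-dimethyl-2-[(trimethylsilyl)methyl]cyclohexyl]ethyl}-6,7,8-trimethoxy-2-methyl-2H-chromen-5-ol (carbinol epimers) | C[Si](C)(C)CC1(O)[C@H](C)CCC[C@]1(C)CC[C@@]1(C)C=Cc2c(O)c(OC)c(OC)c(OC)c2O1
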